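**Target:** 3,5-dibromo-2-(2,4-dibromophenoxy)phenol (13), SMILES Oc1cc(Br)cc(Br)c1Oc1ccc(Br)cc1Br. Numbering used below: ring A is C1 (OH), C2 (O-aryl), C3 (Br), C4 (H), C5 (Br), C6 (H); ring B is C1' (O), C2' (Br), C4' (Br).

## The problem

Compound 13 is achiral and has no stereocenters, so the whole task is one of constitution. Ring A is 1,2,3,5-tetrasubstituted, with its bromines ortho and para to the ether oxygen but meta to the free hydroxyl. Bromination of a 2-aryloxyphenol would go ortho and para to the hydroxyl, so this pattern cannot be written in late by electrophilic substitution. The ether oxygen sits on C2 between OH and Br and faces an ortho bromine on ring B, so a ring-to-ring C–O coupling must join a weak, doubly ortho-flanked phenoxide to a hindered, unactivated aryl partner. The four aryl C–Br bonds rule out copper- or palladium-catalysed etherification and alkyllithium reagents (halogen–metal exchange), and they also rule out hard lithium amides, because each ring has a hydrogen between two bromines that is open to metalation and halogen migration. The free phenol is prone to oxidation and is best revealed last. The feature that opens a different plan is that, going round ring A from the ether carbon, C3–C6 carry Br, H, Br, H, which is exactly the substitution of C3–C6 of 3,5-dibromo-2H-pyran-2-one (9), while the two remaining carbons, C1 and C2, are adjacent and carry the two oxygens, so that an alkyne can deliver them.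

## Retrosynthesis

**13 to 11 (through 12).** The C1–O bond of the phenol is traced back to a C1–B bond in arylboronate 11. Carrying oxygen itself on this carbon through the ring synthesis would put two competing donors on the two-carbon unit and leave its orientation undefined. Boron instead polarises the unit in the sense needed and becomes OH in one mild operation. The forward reaction must oxidise C–B without touching four C–Br bonds.

**11 to 8 + 9 (through 10).** Ring A is cut at C1–C6 and C2–C3. Pyrone 9 supplies C3–C6 with both ring-A bromines in place. Alkynylboronate 8 supplies C1 (boron) and C2 (aryloxy) and carries the whole of ring B. The neighbouring cut, through the diaryl ether oxygen, would require the hindered ring-to-ring C–O coupling described above; the ring cut never forms a C–O bond at a substituted arene. The precursors are a purchasable heterocycle and a linear alkyne. The forward reaction must be a Diels–Alder addition of one regiochemistry (boron-bearing carbon to C6 of 9) followed by decarboxylative aromatisation of the bridged lactone 10.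

**8 to 4 (through 5, 6, 7).** The C(sp)–B bond and the triple bond are traced to the Z-chlorovinyl ether 4: anti elimination gives ynol ether 5, deprotonation gives acetylide 6, and borylation gives borate 7 and then 8. The usual routes to aryloxyacetylides from dihalovinyl ethers need alkyllithium reagents, which the C–Br bonds forbid. A monochloro precursor needs only a silylamide base, which neither exchanges nor metalates the dibromoarene.

**4 to 1 + 2 (through 3).** The O–C(vinyl) bond is cut, giving 2,4-dibromophenol (1) and cis-1,2-dichloroethene (2), which reacts through chloroacetylene (3). This bond later becomes the hindered O–C2 bond of ring A, but here it is made by addition of a phenoxide to an unhindered sp carbon. Both precursors are commodity chemicals. The forward reaction must stop at mono-addition and give the Z alkene, so that H and Cl are anti for the next step.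

## Roads not taken

**Alternative 1:** the route most chemists would draw first cuts the diaryl ether bond O–C1' of ring B. The phenoxide of 2,4-dibromo-6-methoxyphenol A1 would be arylated with bis(2,4-dibromophenyl)iodonium tetrafluoroborate A2 to give the methyl ether A3, which would then be demethylated to 13. The oxygen of A1 is flanked by Br and OMe and is weakly nucleophilic, and the aryl group to be transferred carries an ortho bromine. Copper or palladium catalysis cannot tell the four C–Br bonds from the bond to be coupled, and ring B is not activated for SNAr. The special reagent A2 must therefore be made first, and half of it is discarded. Bromination, reagent synthesis, coupling and demethylation come to no fewer than four steps, and the plan only joins two finished rings. The chosen route makes the same C–O bond on an unhindered two-carbon unit and builds ring A around it. A variant that cuts the other C–O bond of the ether, by SNAr on an ortho-fluorobenzaldehyde followed by Baeyer–Villiger oxidation, is kept as the fallback for step 3.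

**Alternative 2:** an aryne that takes up the ether oxygen and a bromine on adjacent carbons of ring A. The silyl triflate A4 would be converted with CsF into 5-bromo-3-methoxybenzyne A5, and aryne A5 would be trapped by the phenoxide of 1 and then by an electrophilic bromine source. An alkoxy group beside the triple bond sends the nucleophile to the distal aryne carbon, so in A5 the aryloxy group would land meta to the methoxy group. The product would be A6, which has Br between the two oxygens, not the target pattern. Moving the triple bond to the other side of C2 does not help, because a bromine beside the triple bond likewise sends the nucleophile to the far carbon and away from C2. The target needs the incoming oxygen on the central carbon of a 1,2,3-array, which is the position arynes deny to nucleophiles. In the chosen Diels–Alder step the same polarity argument works in favour of the target.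

**Alternative 3:** a union of like polarity, the oxidative cross-coupling of 1 (reacting at oxygen) with 3,5-dibromophenol A7 (reacting at its ortho carbon). This is one step on paper. However, both phenols form phenoxyl radicals, and four pairings are possible. A7 can couple at either ortho carbon or at the para carbon, through C–O or C–C. Self-coupling of 1 leads to the isomeric ether A8. The product 13 is also easier to oxidise than either partner. Nothing in the substrates enforces the one pairing needed. In the chosen plan the connectivity follows from bond polarity in a cycloaddition.

Key step: step 3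

Assumption: 1, 2 and 9 are taken as purchasable; chloroacetylene (3) is generated and consumed only in dilute solution under inert gas and is never isolated.

## Route

**Step 1**
Reactants: 1 2,4-dibromophenol; 2 (Z)-1,2-dichloroethene
Product: 4 (Z)-2,4-dibromo-1-[(2-chloroethenyl)oxy]benzene, via chloroacetylene 3 (not isolated)
Conditions: KOH (1.3 equiv), 2 (4 equiv), DMSO, 25 to 45 °C, N2, closed vessel
Reagents that add atoms: none
Why: Elimination–addition vinylation, the same reaction type as the vinylation of phenols with trichloroethene: hydroxide removes HCl from 2 to give 3, the phenoxide of 1 adds anti to the unsubstituted carbon, and protonation of the chlorovinyl anion with retention sets the Z double bond. The excess of 2 consumes the regenerated hydroxide and protects 4 from further elimination.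

**Step 2**
Reactants: 4 (Z)-2,4-dibromo-1-[(2-chloroethenyl)oxy]benzene
Product: 8 2-[(2,4-dibromophenoxy)ethynyl]-4,4,5,5-tetramethyl-1,3,2-dioxaborolane, via aryl ethynyl ether 5 (not isolated), via potassium acetylide 6 (not isolated), via potassium isopropoxyborate 7 (not isolated)
Conditions: KN(SiMe3)2 (2.2 equiv), THF, −78 to −40 °C; i-PrOBpin, −78 °C to rt; HCl in Et2O (1.2 equiv), −78 °C to rt; filtration under Ar, used crude
Reagents that add atoms: 2-isopropoxy-4,4,5,5-tetramethyl-1,3,2-dioxaborolane, CC(C)OB1OC(C)(C)C(C)(C)O1
Why: Anti-periplanar E2 loss of HCl (in the Z isomer the hydrogen on the oxygen-bearing carbon is trans to Cl) gives ynol ether 5, which the second equivalent of base deprotonates; borylation of the acetylide and release from borate 7 with anhydrous HCl is the standard alkynylboronate synthesis. A silylamide is chosen because alkyllithiums would exchange, and lithium dialkylamides would metalate, the dibromoarene.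

**Step 3**
Reactants: 8 2-[(2,4-dibromophenoxy)ethynyl]-4,4,5,5-tetramethyl-1,3,2-dioxaborolane (1.2 equiv); 9 3,5-dibromo-2H-pyran-2-one
Product: 11 2-[3,5-dibromo-2-(2,4-dibromophenoxy)phenyl]-4,4,5,5-tetramethyl-1,3,2-dioxaborolane, via bicyclic lactone 10 (not isolated)
Conditions: toluene, 110–130 °C, sealed tube, Ar
Reagents that add atoms: none
Why: Inverse-electron-demand Diels–Alder reaction of the electron-poor diene of 9 (C3–C6) with the oxygen-conjugated π bond of 8, followed by retro-Diels–Alder loss of carbon dioxide from the bridged lactone 10. The closest known reaction types are the cycloaddition–decarboxylation of 2-pyrones with alkynylboronates to give arylboronates and the cycloadditions of 9 with enol ethers. Ring A is closed by a [4+2] cycloaddition that forms C1–C6 and C2–C3 (target numbering) as a six-membered carbocycle, which becomes aromatic when the lactone bridge leaves; the two bridgehead stereocenters of racemic 10 are lost, so no stereocenter has to be controlled. The step needs one regiochemistry: the ether oxygen of 8 makes the boron-bearing alkyne carbon the nucleophilic end, and the empty p orbital on boron reinforces this polarisation, so this carbon should bond first to C6 of 9, the electrophilic δ-carbon of the unsaturated lactone, leaving the aryloxy carbon to close onto the bromine-bearing C3. This is the same sense in which donor-substituted alkenes add to 9 (donor carbon next to the C–Br bridgehead), and it also keeps the bulky boronate away from the C3 bromine. The aryloxy group thus ends up between Br and the boron-bearing carbon, as the target requires. Neutral thermal conditions leave the four C–Br bonds and the boronate untouched.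

**Step 4**
Reactants: 11 2-[3,5-dibromo-2-(2,4-dibromophenoxy)phenyl]-4,4,5,5-tetramethyl-1,3,2-dioxaborolane
Product: 13 3,5-dibromo-2-(2,4-dibromophenoxy)phenol, via aryl pinacol borate 12 (not isolated)
Conditions: 30% aq. H2O2, NaOH (2 equiv), THF/H2O, 0 °C to rt; acidic work-up
Reagents that add atoms: hydrogen peroxide, OO
Why: Oxidation of an arylboronic ester with alkaline hydrogen peroxide: hydroperoxide adds to boron, the aryl group migrates from boron to oxygen at the same ring carbon, and borate 12 is hydrolysed to the phenol. Aryl bromides and the diaryl ether are inert to these conditions.

## Compound list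

1 | 2,4-dibromophenol | Oc1ccc(Br)cc1Br | starting material
2 | (Z)-1,2-dichloroethene | Cl/C=C\Cl | starting material
3 | chloroacetylene (chloroethyne) | ClC#C | intermediate (not isolated)
4 | (Z)-2,4-dibromo-1-[(2-chloroethenyl)oxy]benzene | Cl/C=C\Oc1ccc(Br)cc1Br | intermediate
5 | 2,4-dibromo-1-(ethynyloxy)benzene | C#COc1ccc(Br)cc1Br | intermediate (not isolated)
6 | potassium (2,4-dibromophenoxy)ethynide | [K+].[C-]#COc1ccc(Br)cc1Br | intermediate (not isolated)
7 | potassium [(2,4-dibromophenoxy)ethynyl](isopropoxy)(pinacolato)borate | [K+].CC(C)O[B-]1(C#COc2ccc(Br)cc2Br)OC(C)(C)C(C)(C)O1 | intermediate (not isolated)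
8 | 2-[(2,4-dibromophenoxy)ethynyl]-4,4,5,5-tetramethyl-1,3,2-dioxaborolane | CC1(C)OB(C#COc2ccc(Br)cc2Br)OC1(C)C | intermediate
9 | 3,5-dibromo-2H-pyran-2-one | O=C1OC=C(Br)C=C1Br | starting material
10 | 4,7-dibromo-5-(2,4-dibromophenoxy)-6-(4,4,5,5-tetramethyl-1,3,2-dioxaborolan-2-yl)-2-oxabicyclo[2.2.2]octa-5,7-dien-3-one (racemic; the bicycle allows one relative configuration only) | O=C1OC2C(B3OC(C)(C)C(C)(C)O3)=C(Oc3ccc(Br)cc3Br)C1(Br)C=C2Br | intermediate (not isolated)
11 | 2-[3,5-dibromo-2-(2,4-dibromophenoxy)phenyl]-4,4,5,5-tetramethyl-1,3,2-dioxaborolane | CC1(C)OB(OC1(C)C)c1cc(Br)cc(Br)c1Oc1ccc(Br)cc1Br | intermediate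
12 | 2-[3,5-dibromo-2-(2,4-dibromophenoxy)phenoxy]-4,4,5,5-tetramethyl-1,3,2-dioxaborolane | CC1(C)OB(Oc2cc(Br)cc(Br)c2Oc2ccc(Br)cc2Br)OC1(C)C | intermediate (not isolated)
13 | 3,5-dibromo-2-(2,4-dibromophenoxy)phenol | Oc1cc(Br)cc(Br)c1Oc1ccc(Br)cc1Br | target

## Step count and risks

Total steps: 4. Longest linear sequence: 4 (1 to 4 to 8 to 11 to 13).

**Step 3 (key step).** The nucleophilicity of the alkyne is damped by the electron-poor aryloxy group and by boron. The cycloaddition may therefore be slow enough for thermal oligomerisation of the ynol ether to compete, and the regiochemical preference may be eroded at the temperature needed. Fallback, which gives up ring construction: starting from 1, SNAr displacement of fluoride from 3,5-dibromo-2-fluorobenzaldehyde F1 (K2CO3, DMF) would give 3,5-dibromo-2-(2,4-dibromophenoxy)benzaldehyde F2. Baeyer–Villiger oxidation with 3-chloroperoxybenzoic acid would give 3,5-dibromo-2-(2,4-dibromophenoxy)phenyl formate F3, and methanolysis (catalytic K2CO3, MeOH) would return to the route at 13.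

**Step 2.** Two processes threaten this step. The first is protonolysis of the C–B bond or addition of HCl across the electron-rich triple bond while 8 is released from borate 7 and isolated. The second is expulsion of 2,4-dibromophenoxide in place of chloride when 4 is deprotonated, which reverses step 1. Fallback, with silicon as a robust stand-in for boron: starting from 4, acetylide 6 would be trapped with Me3SiCl to give [(2,4-dibromophenoxy)ethynyl]trimethylsilane F4, which can be purified. Cycloaddition with 9 under the conditions of step 3, with loss of carbon dioxide, would give [3,5-dibromo-2-(2,4-dibromophenoxy)phenyl]trimethylsilane F5. Ipso-borodesilylation with BBr3 in CH2Cl2 would give dibromo[3,5-dibromo-2-(2,4-dibromophenoxy)phenyl]borane F6, and alkaline hydrogen peroxide would return to the route at 13.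

**Step 1.** The weakly nucleophilic phenoxide may add too slowly, so that chloroacetylene is lost or consumed by hydroxide. Alternatively 4 may undergo a second elimination and take up a second phenoxide. Fallback, which avoids chloroacetylene: starting from 1, O-vinylation with the 2,4,6-trivinylcyclotriboroxane–pyridine complex and Cu(OAc)2 would give 2,4-dibromo-1-(ethenyloxy)benzene F7. Addition of Br2 at −78 °C would give racemic 2,4-dibromo-1-(1,2-dibromoethoxy)benzene F8. Double dehydrobromination and deprotonation with KN(SiMe3)2 (3.3 equiv) would return to the route at 6, which is borylated as in step 2. In this variant the group lost in the elimination is bromide, which also answers the second concern raised for step 2.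

## Further compounds

F1 | step 3 | 3,5-dibromo-2-fluorobenzaldehyde | O=Cc1cc(Br)cc(Br)c1F
F2 | step 3 | 3,5-dibromo-2-(2,4-dibromophenoxy)benzaldehyde | O=Cc1cc(Br)cc(Br)c1Oc1ccc(Br)cc1Br
F3 | step 3 | 3,5-dibromo-2-(2,4-dibromophenoxy)phenyl formate | O=COc1cc(Br)cc(Br)c1Oc1ccc(Br)cc1Br
F4 | step 2 | [(2,4-dibromophenoxy)ethynyl]trimethylsilane | C[Si](C)(C)C#COc1ccc(Br)cc1Br
F5 | step 2 | [3,5-dibromo-2-(2,4-dibromophenoxy)phenyl]trimethylsilane | C[Si](C)(C)c1cc(Br)cc(Br)c1Oc1ccc(Br)cc1Br
F6 | step 2 | dibromo[3,5-dibromo-2-(2,4-dibromophenoxy)phenyl]borane | BrB(Br)c1cc(Br)cc(Br)c1Oc1ccc(Br)cc1Br
F7 | step 1 | 2,4-dibromo-1-(ethenyloxy)benzene | C=COc1ccc(Br)cc1Br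
F8 | step 1 | 2,4-dibromo-1-(1,2-dibromoethoxy)benzene (racemic) | BrCC(Br)Oc1ccc(Br)cc1Br
A1 | alternative 1 | 2,4-dibromo-6-methoxyphenol | COc1cc(Br)cc(Br)c1O
A2 | alternative 1 | bis(2,4-dibromophenyl)iodonium tetrafluoroborate | Brc1ccc([I+]c2ccc(Br)cc2Br)c(Br)c1.F[B-](F)(F)F
A3 | alternative 1 | 1,5-dibromo-2-(2,4-dibromophenoxy)-3-methoxybenzene | COc1cc(Br)cc(Br)c1Oc1ccc(Br)cc1Br
A4 | alternative 2 | 4-bromo-2-methoxy-6-(trimethylsilyl)phenyl trifluoromethanesulfonate | COc1cc(Br)cc([Si](C)(C)C)c1OS(=O)(=O)C(F)(F)F
A5 | alternative 2 | 5-bromo-3-methoxybenzyne | COC1=CC(Br)=CC#C1
A6 | alternative 2 | 2,5-dibromo-1-(2,4-dibromophenoxy)-3-methoxybenzene | COc1cc(Br)cc(Oc2ccc(Br)cc2Br)c1Br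
A7 | alternative 3 | 3,5-dibromophenol | Oc1cc(Br)cc(Br)c1
A8 | alternative 3 | 2,4-dibromo-6-(2,4-dibromophenoxy)phenol | Oc1c(Br)cc(Br)cc1Oc1ccc(Br)cc1Br
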